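Conventions used throughout: lignan locants are applied to both halves (C7 = ArCH–O, C8 = CH bearing C9H2OH, C8′ = carbinol carbon bearing the C7′ benzyl CH2, C9′ = ring OCH2, O1 = ring oxygen). Unit A is the tetrahydrofuran whose C7 sits on biaryl ring 1; unit B is the tetrahydrofuran whose C7′ sits on biaryl ring 2. ArG = 4-(benzyloxy)-3-methoxyphenyl.

## Analysis of the target

The target 27 is an unsymmetrical dimer of two olivil-type 7,9′-epoxylignans. Each half is a tetrahydrofuran O1–C7–C8–C8′–C9′ in which C7 carries an aryl group, C8 a hydroxymethyl group (C9), and C8′ a tertiary hydroxyl and an arylmethyl group (C7′). The halves are joined by a 5,5′-biaryl bond between two guaiacyl rings, but unit A hangs from the biaryl by its C7 aryl ring and unit B by its C7′ benzyl ring. There are six stereocentres, 7S,8R,8′S in each unit: the C7 aryl and C9 are trans, and the C8′ hydroxyl is anti to C9, so that benzyl and CH2OH are cis and the hydroxyl shares a ring face with the C7 aryl. The biaryl axis has only two ortho oxygens and two ortho hydrogens and is not a stable stereogenic element. The sensitive groups are the four phenols (oxidation, above all of the 2,2′-biphenol), the p-oxygenated benzylic C7–O1 bonds (acid ionisation with epimerisation or Friedel–Crafts closure to an aryltetralin, and hydrogenolysis) and the tertiary homobenzylic alcohols. The difficulty is to set two quaternary carbinol centres, each flanked by two further stereocentres, on a molecule whose halves are attached through different atoms. The plan rests on the C8–C8′ bond of each ring: it joins a CH carrying CH2–O (C9) to a carbon carrying an arylmethyl group and the ring CH2–O (C9′), which is the bond formed when a C8 radical born from a terminal oxirane adds to the inner carbon of an aryl propargyl ether.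

## Retrosynthetic reasoning

**Protecting groups (27 ⇐ 26 ⇐ 25).** The four phenols are carried as benzyl ethers, which survive organometallics, alkoxides, titanium(III) and hydride, and come off last under neutral hydrogenolysis. The C9 hydroxyls are carried as bulky silyl ethers from the ring-forming step onward and are freed by fluoride just before, so that only the fast-cleaving aryl benzyl ethers have to be hydrogenolysed next to the benzylic C7–O1 bonds.

**C8′–O and C7′–H (25 ⇐ 24 ⇐ 23 ⇐ 22).** The tertiary carbinol is traced back to an exocyclic C8′=C7′ benzylidene. Oxygen is added to the alkene face anti to the neighbouring C8 substituent (spiro-oxirane 24), and hydride is then delivered to the secondary benzylic C7′. The C8′–O bond is never broken afterwards, so the face selectivity of the oxidation is the C8′ configuration. Cutting here keeps the tertiary alcohol out of the ring-forming step and lets the C8 centre, once made, control C8′.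

**Both C8–C8′ bonds (22 ⇐ 21).** This is the central disconnection. Cutting C8–C8′ in each ring gives a C8 radical with an oxygen on C9 and an alkyne C8′≡C7′ tethered through O1–C9′. The radical precursor is a terminal oxirane (C8–C9) opened by a titanium(III) one-electron donor. One operation then forms two C–C bonds, two rings and both C8 centres, with C9 and C9′ already at their final oxidation level. The two sites differ in how they are attached to the biaryl but are the same functional array, so the asymmetry of the dimer does not matter to this step.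

**Oxiranes from alkenes (21 ⇐ 20).** The oxirane is only a radical precursor and its C8 configuration is lost in the planar radical. It is therefore introduced last, without stereocontrol, on the two vinyl groups of 20.

**Ether bonds O1–C9′ (20 ⇐ 19 + 4; 16 ⇐ 15 + 9).** Each ether is cut at the propargylic CH2–O bond and not at C7–O. C7 is a stereocentre on an electron-rich benzylic, allylic carbon that would ionise if it were the electrophile. With the C7 oxygen as nucleophile and a primary propargylic bromide as electrophile, the C7–O bond is never broken and the configuration of the resolved carbinols 15 and 4 passes unchanged into 21.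

**Propargylic carbons C9′ and alkynes C7′≡C8′ (19 ⇐ 18 ⇐ 16; 9 ⇐ 8 ⇐ 6 ⇐ 1 + 5; 13 ⇐ 12 + 5).** C9′ is added to a terminal aryl alkyne as a one-carbon electrophile, and the alkyne comes from an aryl aldehyde by one-carbon homologation with 5. The former formyl carbon becomes C7′, so the benzyl carbon of each unit is a vanillin aldehyde carbon.

**C7–C8 bonds and absolute configuration (15 ⇐ 14 ⇐ 13 + 2; 4 ⇐ 3 ⇐ 1 + 2).** The C7 carbinols come from addition of 2 to the aldehydes, followed by kinetic resolution to the S enantiomers. All six stereocentres of 27 derive from these two resolutions: C7 directly, C8 through the cyclisation, C8′ through the oxidation.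

**Biaryl and its desymmetrisation (13 ⇐ 12 ⇐ 11 ⇐ 10).** The biaryl bond is the one formed by oxidative ortho–ortho coupling of vanillin 10, which gives the symmetrical dialdehyde 11 in one step. The two formyl groups of 12 are told apart by a single statistical mono-homologation to 13. The alkyne is installed before the carbinol so that the ring-1 carbinol 14 is created in a molecule with no other stereocentre, which makes its resolution a plain enantiomer separation.

## Alternatives that were turned down

**Alternative 1: butenolide–alkyne photocycloaddition and cyclobutene cleavage.** The disconnection is C8–C9 and C8′–C7′ of unit B. The ring atoms C7, C8, C8′ and C9′ come from the (S)-3-benzyloxy-5-aryl-butenolide A1, and C9 and C7′ from the ethynyl group on ring 2 of A2, a biaryl that already carries a finished, protected unit A. Sensitised irradiation would add the alkyne across the C8=C8′ bond to give the cis-fused cyclobutene lactone A3. Oxidative cleavage of the cyclobutene, reduction of the C9 aldehyde, deoxygenation of the C7′ aryl ketone and reduction of the lactone carbonyl C9′ to CH2 would follow.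

- For: the oxygen on C8′ is in place before the C–C bonds form. The cis ring fusion forces C9 and C7′ onto one face, which is the required CH2OH/benzyl relationship, and the C7 aryl sends the alkyne to the opposite face, which gives 7,8-trans. On this point it is stronger than the chosen plan, which sets C8′ by a later face-selective oxidation.
- Against: nothing in A1 or A2 secures which alkyne carbon bonds to C8′. A2, with its aryl alkyne and biaryl chromophore, absorbs light and can quench the enone triplet. An intermolecular photocycloaddition needs one partner in excess, and both are advanced. After A3, three carbons (C9, C7′, C9′) need separate redox adjustment, and the ketone deoxygenation and the lactone-to-ether reduction call for acidic reducing conditions that threaten the benzylic C7–O bonds. It builds unit B only, so unit A needs a second campaign.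
- Comparison: the chosen route gives up the built-in C8′ oxygen but closes both rings in one neutral step with C9 and C9′ at their final oxidation level.

**Alternative 2: double lactone enolate hydroxylation.** The disconnection is the two C8′–O bonds. The precursor is the bis-lactone A4, in which C9′ is a lactone carbonyl and C8′ carries the benzyl group and a hydrogen. Double enolisation and oxidation with an electrophilic N-sulfonyloxaziridine would give the bis(α-hydroxy lactone) A5.

- For: it is two-directional, like the chosen plan. The enolate carbon C8′ is planar and directly flanked by C8 with its benzyloxymethyl group, so the oxidant comes anti to C9 and gives the right C8′ configuration. This facial bias is probably more dependable than that of an exocyclic alkene, whose face anti to C9 also carries the C7 aryl.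
- Against: A4 already contains all four C7/C8 centres and both benzyl groups, so making it is a full lignan-lactone synthesis carried out twice on an unsymmetrical biaryl. After A5, both lactone carbonyls must be taken down to CH2 next to a free tertiary hydroxyl. That means either reduction to the triol and re-closure of the ring (which has to single out one hydroxyl and risks ionising C7) or a lactol/silane reduction under Lewis acid, again on acid-labile benzylic ethers.
- Comparison: the chosen route answers the stronger face control of A5 with a bulky silyl group on C9–O and an osmylation fallback. In return C9′ is an ether CH2 from the start, and ring closure and the C8 centre come in the same step.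

**Alternative 3: oxocarbenium–allylsilane annulation around the biaryl aldehyde.** The disconnection is O1–C7 and C7–C8 of unit A. The aldehyde A6 (ring 1 formyl, finished unit B on ring 2) would be condensed with the diol allylsilane A7, which holds the preformed C8′ carbinol, C9′H2OH, the benzyl group and an allylsilane whose γ-carbon becomes C8. A Lewis acid would open the acetal to the C7 oxocarbenium ion, and the allylsilane would trap it to give A8 with a vinyl group on C8. Oxidative cleavage and reduction would then give C9H2OH.

- For: it is convergent, and the quaternary C8′ carbinol is made beforehand in an acyclic fragment by reagent-controlled oxidation, independent of any ring bias. That is stronger than the chosen plan on this centre. The ring also forms at the right oxidation level.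
- Against: a Lewis acid and a benzylic oxocarbenium ion on an electron-rich ring must coexist with the acid-labile 2-aryl-tetrahydrofuran and tertiary alcohol of unit B. C7 and C8 are both set in the cyclisation and must come out 7,8-trans with the vinyl group cis to the C8′ benzyl, and next to a quaternary centre nothing in A6 or A7 secures this. It serves unit A only, because unit B is attached through its benzyl carbon, so a second strategy is still needed.
- Comparison: the chosen route gives up reagent control at C8′ but treats both halves with one neutral reaction, whatever their mode of attachment.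

Key step: step 16

Assumption: the biaryl axis rotates freely at ambient temperature, so axial isomers are not counted or controlled.

## Route

Step 1
Reactants: 1 4-(benzyloxy)-3-methoxybenzaldehyde (O-benzylvanillin); 2 vinylmagnesium bromide
Product: 3 rac-1-[4-(benzyloxy)-3-methoxyphenyl]prop-2-en-1-ol
Conditions: THF, −78 → 0 °C; sat. aq. NH4Cl
Reagents that add atoms: vinylmagnesium bromide (2), C=C[Mg]Br
Why: Grignard 1,2-addition to the aromatic aldehyde forms the C7–C8 bond of unit B; C7 is formed racemic and is resolved in step 2; the neutral quench avoids acid-promoted allylic transposition of the electron-rich carbinol.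

Step 2
Reactants: 3 rac-1-[4-(benzyloxy)-3-methoxyphenyl]prop-2-en-1-ol
Product: 4 (S)-1-[4-(benzyloxy)-3-methoxyphenyl]prop-2-en-1-ol
Conditions: Ti(OiPr)4 (0.2 equiv), L-(+)-DIPT (0.25 equiv), t-BuOOH (0.6 equiv), 4 Å MS, CH2Cl2, −20 °C, run to about 55–60% conversion; NaOH/brine work-up
Reagents that add atoms: none
Why: Sharpless kinetic resolution; with L-(+)-tartrate the R carbinol is epoxidised fast (to its erythro epoxy alcohol), so running past half conversion should leave the S carbinol in high enantiopurity, which fixes C7 of unit B.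

Step 3
Reactants: 1 4-(benzyloxy)-3-methoxybenzaldehyde; 5 dimethyl (1-diazo-2-oxopropyl)phosphonate
Product: 6 1-(benzyloxy)-4-ethynyl-2-methoxybenzene
Conditions: K2CO3, MeOH, rt
Reagents that add atoms: dimethyl (1-diazo-2-oxopropyl)phosphonate (5), COP(=O)(OC)C(=[N+]=[N-])C(C)=O
Why: Seyferth–Gilbert homologation in its Ohira–Bestmann form; methanolysis frees the diazomethylphosphonate anion, olefination gives a diazoalkene that loses N2, and a 1,2-hydrogen shift gives the terminal aryl alkyne.

Step 4
Reactants: 6 1-(benzyloxy)-4-ethynyl-2-methoxybenzene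
Product: 8 3-[4-(benzyloxy)-3-methoxyphenyl]prop-2-yn-1-ol, via lithium acetylide 7 (not isolated)
Conditions: n-BuLi, THF, −78 °C; (CH2O)n, −78 °C → rt; sat. aq. NH4Cl
Reagents that add atoms: paraformaldehyde (formaldehyde unit), C=O
Why: Deprotonation of the terminal alkyne and addition of the acetylide to formaldehyde adds the future C9′ of unit A.

Step 5
Reactants: 8 3-[4-(benzyloxy)-3-methoxyphenyl]prop-2-yn-1-ol
Product: 9 1-(benzyloxy)-4-(3-bromoprop-1-yn-1-yl)-2-methoxybenzene
Conditions: CBr4, PPh3, CH2Cl2, 0 °C
Reagents that add atoms: carbon tetrabromide, BrC(Br)(Br)Br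
Why: Appel bromination of a primary propargylic alcohol under neutral conditions; the bromide is used soon after it is made.

Step 6
Reactants: 10 vanillin (two molecules)
Product: 11 divanillin (6,6′-dihydroxy-5,5′-dimethoxybiphenyl-3,3′-dicarbaldehyde)
Conditions: Na2S2O8, FeSO4·7H2O (cat.), H2O, 50 °C
Reagents that add atoms: none
Why: Oxidative phenol coupling; the phenoxy radical can only couple at the free ortho position (para is blocked by CHO, the other ortho by OMe), and the sparingly soluble dimer should precipitate and escape further oxidation.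

Step 7
Reactants: 11 divanillin
Product: 12 6,6′-bis(benzyloxy)-5,5′-dimethoxybiphenyl-3,3′-dicarbaldehyde
Conditions: BnBr, K2CO3, DMF, 60 °C
Reagents that add atoms: benzyl bromide, BrCc1ccccc1
Why: Williamson O-benzylation of both phenols gives a soluble, base- and organometallic-stable dialdehyde.

Step 8
Reactants: 12 6,6′-bis(benzyloxy)-5,5′-dimethoxybiphenyl-3,3′-dicarbaldehyde; 5 dimethyl (1-diazo-2-oxopropyl)phosphonate
Product: 13 6,6′-bis(benzyloxy)-3′-ethynyl-5,5′-dimethoxybiphenyl-3-carbaldehyde
Conditions: 5 (1.0 equiv), K2CO3, MeOH–THF, rt; chromatography, recovered 12 recycled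
Reagents that add atoms: dimethyl (1-diazo-2-oxopropyl)phosphonate (5), COP(=O)(OC)C(=[N+]=[N-])C(C)=O
Why: The same Ohira–Bestmann homologation with one equivalent; the two formyl groups sit on different rings of a twisted biaryl and react independently, so a statistical mixture is expected from which the mono-alkyne is separated by polarity.

Step 9
Reactants: 13 6,6′-bis(benzyloxy)-3′-ethynyl-5,5′-dimethoxybiphenyl-3-carbaldehyde; 2 vinylmagnesium bromide
Product: 14 rac-1-[6,6′-bis(benzyloxy)-3′-ethynyl-5,5′-dimethoxybiphenyl-3-yl]prop-2-en-1-ol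
Conditions: CH2=CHMgBr (2.5 equiv), THF, −78 → 0 °C; sat. aq. NH4Cl
Reagents that add atoms: vinylmagnesium bromide (2), C=C[Mg]Br
Why: Grignard addition to the remaining aldehyde; the excess covers the equivalent consumed by the terminal alkyne, which is reprotonated on work-up; C7 of unit A is formed racemic in a molecule with no other stereocentre.

Step 10
Reactants: 14 rac-1-[6,6′-bis(benzyloxy)-3′-ethynyl-5,5′-dimethoxybiphenyl-3-yl]prop-2-en-1-ol
Product: 15 (S)-1-[6,6′-bis(benzyloxy)-3′-ethynyl-5,5′-dimethoxybiphenyl-3-yl]prop-2-en-1-ol
Conditions: Ti(OiPr)4 (0.2 equiv), L-(+)-DIPT (0.25 equiv), t-BuOOH (0.6 equiv), 4 Å MS, CH2Cl2, −20 °C, run to about 55–60% conversion; NaOH/brine work-up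
Reagents that add atoms: none
Why: Sharpless kinetic resolution as in step 2; the R carbinol is consumed as its epoxy alcohol and the S carbinol remains, which fixes C7 of unit A; the alkyne and the arenes are inert to the titanium–peroxide reagent.

Step 11
Reactants: 15 (S)-1-[6,6′-bis(benzyloxy)-3′-ethynyl-5,5′-dimethoxybiphenyl-3-yl]prop-2-en-1-ol; 9 1-(benzyloxy)-4-(3-bromoprop-1-yn-1-yl)-2-methoxybenzene
Product: 16 (S)-allyl propargyl ether of unit A (ring 1: CH(CH=CH2)–O–CH2–C≡C–ArG; ring 2: C≡CH)
Conditions: NaH (1.1 equiv), THF, 0 °C; then 9, n-Bu4NI (cat.), 0 °C → rt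
Reagents that add atoms: none
Why: Williamson etherification; the sodium alkoxide displaces the primary propargylic bromide by SN2, the C7–O bond is not broken so C7 keeps its configuration, and with one equivalent of base in THF the alkoxide forms in preference to the acetylide.

Step 12
Reactants: 16 (S)-allyl propargyl ether of unit A
Product: 18 ring-2 propargylic alcohol (ring 2: C≡C–CH2OH; ring 1 as in 16), via lithium acetylide 17 (not isolated)
Conditions: n-BuLi (1.0 equiv), THF, −78 °C; (CH2O)n, −78 °C → rt; sat. aq. NH4Cl
Reagents that add atoms: paraformaldehyde (formaldehyde unit), C=O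
Why: The single terminal alkyne is the most acidic C–H by a wide margin, so one equivalent of base at low temperature should leave the ether C–H bonds alone; addition to formaldehyde adds C9′ of unit B.

Step 13
Reactants: 18 ring-2 propargylic alcohol
Product: 19 ring-2 propargylic bromide (ring 2: C≡C–CH2Br; ring 1 as in 16)
Conditions: CBr4, PPh3, CH2Cl2, 0 °C
Reagents that add atoms: carbon tetrabromide, BrC(Br)(Br)Br
Why: Appel bromination under neutral conditions, compatible with the allyl ether, the alkynes and the benzyl ethers.

Step 14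
Reactants: 19 ring-2 propargylic bromide; 4 (S)-1-[4-(benzyloxy)-3-methoxyphenyl]prop-2-en-1-ol
Product: 20 bis(allyl propargyl ether), both C7 centres S
Conditions: 4, NaH, THF, 0 °C; then 19, n-Bu4NI (cat.), 0 °C → rt
Reagents that add atoms: none
Why: Second Williamson etherification, as in step 11, with the alkoxide of 4 as nucleophile; it completes both O1–C9′ bonds with both C7 centres untouched.

Step 15
Reactants: 20 bis(allyl propargyl ether)
Product: 21 bis(epoxy propargyl ether), both C7 centres retained (R by the CIP change), mixture of epimers at the two oxirane CH carbons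
Conditions: mCPBA (excess), NaHCO3, CH2Cl2, 0 °C → rt
Reagents that add atoms: 3-chloroperbenzoic acid, OOC(=O)c1cccc(Cl)c1
Why: Prilezhaev epoxidation of the two monosubstituted alkenes; peracids react with alkenes much faster than with disubstituted alkynes, the bicarbonate buffer protects the benzylic ethers, and no facial control is needed because C8 becomes a planar radical in step 16.

Step 16
Reactants: 21 bis(epoxy propargyl ether)
Product: 22 bis(4-benzylidene-tetrahydrofuran) diol, 7S,8R in both rings, alkenes drawn E,E
Conditions: Cp2TiCl2 (5–6 equiv), Zn dust, THF, rt; the green Cp2TiCl solution added slowly to 21 in THF, rt; then cold dilute aq. HCl, brief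
Reagents that add atoms: none
Why: Titanocene(III) chloride, made in the flask from Cp2TiCl2 and zinc, transfers one electron to each oxirane, and the C8–O bond (the one to the more substituted carbon) breaks to leave C9 as a titanium(IV) alkoxide and a secondary radical at C8. Each radical adds to the near alkyne carbon C8′ in a 5-exo-dig closure (ring atoms C8, C7, O1, C9′, C8′), which is favoured over 6-endo attack by orbital overlap and because it gives an aryl-conjugated vinyl radical at C7′; this radical is reduced by a second titanium(III) or takes hydrogen from THF, and the Ti–C and Ti–O bonds are protonated on work-up. The closest known reaction type is the titanocene(III)-mediated epoxide-opening cyclisation of epoxy allyl and propargyl ethers to 2-aryl-3-(hydroxymethyl)tetrahydrofurans; here it runs twice in one molecule, at two sites insulated from each other by the biaryl. The only new stereocentre in each ring is C8, and it is controlled by the resolved C7 centre: in the envelope-like transition state the C7 aryl is pseudo-equatorial and the CH2OTi group on the radical carbon turns away from it, which gives the 7,8-trans ring. Because the C8 radical is planar, both oxirane epimers of 21 should converge on the same product. The alkene geometry (E expected from trapping of the vinyl radical on its open C9′ side) does not matter, since C7′ ends as CH2. The step needs cyclisation to outrun capture of the C8 radical by a second titanium(III), which would lead to β-elimination and loss of the oxygen; slow addition keeps the titanium(III) concentration low, and the short ether tether makes the ring closure fast.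

Step 17
Reactants: 22 bis(4-benzylidene-tetrahydrofuran) diol
Product: 23 bis(tert-butyldiphenylsilyl) ether of 22
Conditions: TBDPSCl, imidazole, DMF, rt
Reagents that add atoms: tert-butyl(chloro)diphenylsilane, CC(C)(C)[Si](Cl)(c1ccccc1)c1ccccc1
Why: Silylation of the two primary alcohols removes the hydroxyl that could direct an oxidant to the syn face, adds bulk on the C9 side of each alkene, and leaves only aryl benzyl ethers for the final hydrogenolysis.

Step 18
Reactants: 23 bis(tert-butyldiphenylsilyl) ether
Product: 25 bis(tertiary alcohol), 7S,8R,8′S in both units, C9–OTBDPS, four aryl benzyl ethers, via bis(spiro-oxirane) 24 (not isolated)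
Conditions: DMDO, acetone–CH2Cl2, −20 → 0 °C; evaporate cold; LiEt3BH, THF, 0 °C → rt; H2O
Reagents that add atoms: dimethyldioxirane, CC1(C)OO1
Why: Neutral dioxirane epoxidation of the electron-rich benzylidenes should occur on the face anti to the adjacent C8–CH2OTBDPS group, which places the C8′–O bond trans to C9 and so sets C8′; the labile p-alkoxyaryl oxiranes are not isolated but opened by SN2 hydride delivery from the borohydride at the secondary benzylic C7′ and not at the quaternary C8′, so the C8′–O bond stays intact and C7′ becomes CH2.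

Step 19
Reactants: 25 bis(tertiary alcohol) bis(silyl ether)
Product: 26 tetra-O-benzyl ether of the target (four phenols benzylated, all six hydroxyls free)
Conditions: TBAF, THF, rt
Reagents that add atoms: none
Why: Fluoride cleavage of the silyl ethers under non-acidic conditions; it is done while the phenols are still protected, so that no oxidation-prone phenoxide is exposed to base.

Step 20
Reactants: 26 tetra-O-benzyl ether of the target
Product: 27 target CNP0269573.1
Conditions: H2 (1 atm), 10% Pd/C, EtOAc–MeOH, rt; stopped as soon as debenzylation is complete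
Reagents that add atoms: none
Why: Catalytic hydrogenolysis of the four aryl benzyl ethers, which cleave much faster than the cyclic benzylic C7–O1 ethers; neutral conditions avoid ionisation at C7, and no stereocentre is touched.

## Compound list

1 | 4-(benzyloxy)-3-methoxybenzaldehyde (O-benzylvanillin) | COc1cc(C=O)ccc1OCc1ccccc1 | starting material
2 | vinylmagnesium bromide | C=C[Mg]Br | starting material
3 | rac-1-[4-(benzyloxy)-3-methoxyphenyl]prop-2-en-1-ol | C=CC(O)c1ccc(OCc2ccccc2)c(OC)c1 | intermediate
4 | (S)-1-[4-(benzyloxy)-3-methoxyphenyl]prop-2-en-1-ol | C=C[C@H](O)c1ccc(OCc2ccccc2)c(OC)c1 | intermediate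
5 | dimethyl (1-diazo-2-oxopropyl)phosphonate | COP(=O)(OC)C(=[N+]=[N-])C(C)=O | starting material
6 | 1-(benzyloxy)-4-ethynyl-2-methoxybenzene | C#Cc1ccc(OCc2ccccc2)c(OC)c1 | intermediate
7 | lithium acetylide of 6 | [Li]C#Cc1ccc(OCc2ccccc2)c(OC)c1 | intermediate
8 | 3-[4-(benzyloxy)-3-methoxyphenyl]prop-2-yn-1-ol | OCC#Cc1ccc(OCc2ccccc2)c(OC)c1 | intermediate
9 | 1-(benzyloxy)-4-(3-bromoprop-1-yn-1-yl)-2-methoxybenzene | BrCC#Cc1ccc(OCc2ccccc2)c(OC)c1 | intermediate
10 | vanillin | COc1cc(C=O)ccc1O | starting material
11 | divanillin (6,6′-dihydroxy-5,5′-dimethoxybiphenyl-3,3′-dicarbaldehyde) | COc1cc(C=O)cc(-c2cc(C=O)cc(OC)c2O)c1O | intermediate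
12 | 6,6′-bis(benzyloxy)-5,5′-dimethoxybiphenyl-3,3′-dicarbaldehyde | O=Cc3cc(OC)c(OCc9ccccc9)c(-c4cc(C=O)cc(OC)c4OCc9ccccc9)c3 | intermediate
13 | 6,6′-bis(benzyloxy)-3′-ethynyl-5,5′-dimethoxybiphenyl-3-carbaldehyde | O=Cc3cc(OC)c(OCc9ccccc9)c(-c4cc(C#C)cc(OC)c4OCc9ccccc9)c3 | intermediate
14 | rac-1-[6,6′-bis(benzyloxy)-3′-ethynyl-5,5′-dimethoxybiphenyl-3-yl]prop-2-en-1-ol | C=CC(O)c3cc(OC)c(OCc9ccccc9)c(-c4cc(C#C)cc(OC)c4OCc9ccccc9)c3 | intermediate
15 | (S)-1-[6,6′-bis(benzyloxy)-3′-ethynyl-5,5′-dimethoxybiphenyl-3-yl]prop-2-en-1-ol | C=C[C@H](O)c3cc(OC)c(OCc9ccccc9)c(-c4cc(C#C)cc(OC)c4OCc9ccccc9)c3 | intermediate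
16 | 6,6′-bis(benzyloxy)-3-[(1S)-1-{[3-(ArG)prop-2-yn-1-yl]oxy}prop-2-en-1-yl]-3′-ethynyl-5,5′-dimethoxybiphenyl | COc1cc(C#CCO[C@H](c3cc(OC)c(OCc9ccccc9)c(-c4cc(C#C)cc(OC)c4OCc9ccccc9)c3)C=C)ccc1OCc9ccccc9 | intermediate
17 | lithium acetylide of 16 | COc1cc(C#CCO[C@H](c3cc(OC)c(OCc9ccccc9)c(-c4cc(C#C[Li])cc(OC)c4OCc9ccccc9)c3)C=C)ccc1OCc9ccccc9 | intermediate
18 | ring-2 propargylic alcohol: as 16 with C≡C–CH2OH on ring 2, C7 (S) | COc1cc(C#CCO[C@H](c3cc(OC)c(OCc9ccccc9)c(-c4cc(C#CCO)cc(OC)c4OCc9ccccc9)c3)C=C)ccc1OCc9ccccc9 | intermediate
19 | ring-2 propargylic bromide: as 16 with C≡C–CH2Br on ring 2, C7 (S) | COc1cc(C#CCO[C@H](c3cc(OC)c(OCc9ccccc9)c(-c4cc(C#CCBr)cc(OC)c4OCc9ccccc9)c3)C=C)ccc1OCc9ccccc9 | intermediate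
20 | bis(allyl propargyl ether): ring 1 carries (1S)-CH(CH=CH2)–O–CH2–C≡C–ArG, ring 2 carries C≡C–CH2–O–(1S)-CH(ArG)(CH=CH2) | COc1cc(C#CCO[C@H](c3cc(OC)c(OCc9ccccc9)c(-c4cc(C#CCO[C@H](c6ccc(OCc9ccccc9)c(OC)c6)C=C)cc(OC)c4OCc9ccccc9)c3)C=C)ccc1OCc9ccccc9 | intermediate
21 | bis(epoxy propargyl ether): as 20 with oxiran-2-yl in place of each vinyl; both C7 configurations retained (R by CIP), oxirane CH as both epimers | COc1cc(C#CCO[C@H](c3cc(OC)c(OCc9ccccc9)c(-c4cc(C#CCO[C@H](c6ccc(OCc9ccccc9)c(OC)c6)C5CO5)cc(OC)c4OCc9ccccc9)c3)C2CO2)ccc1OCc9ccccc9 | intermediate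
22 | bis(4-benzylidene-tetrahydrofuran) diol: each ring (7S,8R)-2-aryl-3-(hydroxymethyl)-4-(arylmethylidene)tetrahydrofuran, 2,3-trans, alkenes drawn E | COc1cc(/C=C2/CO[C@H](c3cc(OC)c(OCc9ccccc9)c(-c4cc(/C=C5/CO[C@H](c6ccc(OCc9ccccc9)c(OC)c6)[C@H]5CO)cc(OC)c4OCc9ccccc9)c3)[C@H]2CO)ccc1OCc9ccccc9 | intermediate
23 | bis(C9–O-TBDPS) ether of 22 | COc1cc(/C=C2/CO[C@H](c3cc(OC)c(OCc9ccccc9)c(-c4cc(/C=C5/CO[C@H](c6ccc(OCc9ccccc9)c(OC)c6)[C@H]5CO[Si](c9ccccc9)(c9ccccc9)C(C)(C)C)cc(OC)c4OCc9ccccc9)c3)[C@H]2CO[Si](c9ccccc9)(c9ccccc9)C(C)(C)C)ccc1OCc9ccccc9 | intermediate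
24 | bis(spiro-oxirane) of 23: oxirane oxygen on C8′ anti to C8–CH2OTBDPS (syn to the C7 aryl) in both units | COc1cc([C@@H]7O[C@@]72CO[C@H](c3cc(OC)c(OCc9ccccc9)c(-c4cc([C@@H]8O[C@@]85CO[C@H](c6ccc(OCc9ccccc9)c(OC)c6)[C@H]5CO[Si](c9ccccc9)(c9ccccc9)C(C)(C)C)cc(OC)c4OCc9ccccc9)c3)[C@H]2CO[Si](c9ccccc9)(c9ccccc9)C(C)(C)C)ccc1OCc9ccccc9 | intermediate
25 | bis(tertiary alcohol), 7S,8R,8′S in both units, C9–OTBDPS, four aryl benzyl ethers | COc1cc(C[C@@]2(O)CO[C@H](c3cc(OC)c(OCc9ccccc9)c(-c4cc(C[C@@]5(O)CO[C@H](c6ccc(OCc9ccccc9)c(OC)c6)[C@H]5CO[Si](c9ccccc9)(c9ccccc9)C(C)(C)C)cc(OC)c4OCc9ccccc9)c3)[C@H]2CO[Si](c9ccccc9)(c9ccccc9)C(C)(C)C)ccc1OCc9ccccc9 | intermediate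
26 | tetra-O-benzyl ether of the target (7S,8R,8′S in both units) | COc1cc(C[C@@]2(O)CO[C@H](c3cc(OC)c(OCc9ccccc9)c(-c4cc(C[C@@]5(O)CO[C@H](c6ccc(OCc9ccccc9)c(OC)c6)[C@H]5CO)cc(OC)c4OCc9ccccc9)c3)[C@H]2CO)ccc1OCc9ccccc9 | intermediate
27 | CNP0269573.1 (7S,8R,8′S in both units) | COc1cc(C[C@@]2(O)CO[C@H](c3cc(OC)c(O)c(-c4cc(C[C@@]5(O)CO[C@H](c6ccc(O)c(OC)c6)[C@H]5CO)cc(OC)c4O)c3)[C@H]2CO)ccc1O | target

## Step count and least certain steps

Total step count: 20. Longest linear sequence: 15 steps, from vanillin 10 to 27 through steps 6–20. The two side branches are steps 1–2 (to 4) and steps 3–5 (to 9).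

**Step 16 (key step).** The most likely failure is interception of the C8 radical by a second titanium(III) before it cyclises, followed by β-elimination to the alkene (loss of the oxygen) or protonation to the uncyclised alcohol. Two rings must close in one molecule, so every such leak, and any incomplete 7,8-trans preference, counts twice and gives half-cyclised and diastereomeric material. The fallback makes the same C8 radicals with tin hydride from thionocarbonates instead of with titanium from oxiranes. It sets out from 20. Osmium-catalysed dihydroxylation of the two vinyl groups (OsO4 cat., NMO; the alkynes are left alone) gives the bis(1,2-diol) F1. Selective silylation of the primary hydroxyls (TBDPSCl, imidazole) gives the bis(silyl ether) F2. The secondary C8 hydroxyls are converted with phenyl chlorothionoformate, pyridine and DMAP into the bis(O-phenyl thionocarbonate) F3. Bu3SnH and AIBN in benzene at 80 °C then break the C8–O bonds (Barton–McCombie fragmentation), the radicals close 5-exo-dig as before, and the vinyl radicals take hydrogen from the stannane. This gives the silyl ether directly, and the route is rejoined at 23.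

**Step 8.** The mono-homologation is statistical, so at best about half of the dialdehyde can end as 13, and the separation from 12 and the bis-alkyne rests on modest polarity differences. The fallback builds the unsymmetrical biaryl by cross-coupling of two differentiated monomers and sets out from 10. Bromination (Br2, AcOH) gives 5-bromovanillin F4, and benzylation (BnBr, K2CO3) gives 4-(benzyloxy)-3-bromo-5-methoxybenzaldehyde F5. One portion is borylated (B2pin2, Pd(dppf)Cl2, KOAc) to the formyl aryl boronate F6. Another portion is homologated with 5 (K2CO3, MeOH) to the bromo aryl alkyne F7. Suzuki–Miyaura coupling of F6 with F7 (Pd(dppf)Cl2, aq. K3PO4, dioxane, copper-free so that the terminal alkyne is left alone) rejoins the route at 13.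

**Step 10 (and step 2).** The rate difference between the enantiomers may be too small for the bulky biaryl carbinol, and titanium(IV) may ionise or transpose the electron-rich aryl vinyl carbinol. Either would erode the enantiopurity on which all six stereocentres depend. The fallback is an enzymatic acylative resolution and sets out from 14. An immobilised lipase with vinyl acetate in an ether solvent at 30–40 °C should acylate the R enantiomer to the (R)-acetate F8, which is removed by chromatography. The unreacted S alcohol rejoins the route at 15. The same treatment of 3 would return 4.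

**Step 15.** The monosubstituted, oxygen-deactivated alkenes are slow towards peracid. Prolonged exposure may leave mono-epoxide behind or begin to oxidise the electron-rich aryl alkynes. The fallback builds the oxiranes by displacement and sets out from 20. Dihydroxylation as above gives the bis(1,2-diol) F1. Selective sulfonylation of the primary hydroxyls (TsCl, Et3N, cat. Bu2SnO) gives the bis(primary tosylate) F9. K2CO3 in MeOH closes both oxiranes and rejoins the route at 21.

**Step 18.** The face of each benzylidene that must be attacked is anti to the adjacent C8 substituent but syn to the more remote C7 aryl, so the facial selectivity may be incomplete, particularly for any Z alkene. The p-alkoxyaryl oxirane may also rearrange to a carbonyl compound before it is reduced. The fallback replaces epoxidation and hydride opening by osmylation and radical deoxygenation and sets out from 23. Dihydroxylation with the bulkier osmium reagent (OsO4 cat., NMO) gives the stable bis(C7′,C8′-diol) F10, whose isomers can be separated if needed. Thiocarbonyldiimidazole and DMAP in warm toluene give the bis(cyclic thionocarbonate) F11. Bu3SnH and AIBN cleave the C7′–O bond selectively, because this gives the benzylic radical, and mild methanolysis (K2CO3, MeOH) frees the tertiary hydroxyl. The route is rejoined at 25.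

## Further compounds

F1 | step 16 | bis(1,2-diol) from 20 (each vinyl group as CH(OH)CH2OH, C8 epimers, both C7 retained) | COc1cc(C#CCO[C@H](c3cc(OC)c(OCc9ccccc9)c(-c4cc(C#CCO[C@H](c6ccc(OCc9ccccc9)c(OC)c6)C(O)CO)cc(OC)c4OCc9ccccc9)c3)C(O)CO)ccc1OCc9ccccc9
F2 | step 16 | bis(primary TBDPS ether) of F1 | COc1cc(C#CCO[C@H](c3cc(OC)c(OCc9ccccc9)c(-c4cc(C#CCO[C@H](c6ccc(OCc9ccccc9)c(OC)c6)C(O)CO[Si](c9ccccc9)(c9ccccc9)C(C)(C)C)cc(OC)c4OCc9ccccc9)c3)C(O)CO[Si](c9ccccc9)(c9ccccc9)C(C)(C)C)ccc1OCc9ccccc9
F3 | step 16 | bis(O-phenyl thionocarbonate) of F2 at the C8 hydroxyls | COc1cc(C#CCO[C@H](c3cc(OC)c(OCc9ccccc9)c(-c4cc(C#CCO[C@H](c6ccc(OCc9ccccc9)c(OC)c6)C(OC(=S)Oc9ccccc9)CO[Si](c9ccccc9)(c9ccccc9)C(C)(C)C)cc(OC)c4OCc9ccccc9)c3)C(OC(=S)Oc9ccccc9)CO[Si](c9ccccc9)(c9ccccc9)C(C)(C)C)ccc1OCc9ccccc9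
F4 | step 8 | 5-bromovanillin | COc1cc(C=O)cc(Br)c1O
F5 | step 8 | 4-(benzyloxy)-3-bromo-5-methoxybenzaldehyde | COc1cc(C=O)cc(Br)c1OCc1ccccc1
F6 | step 8 | 4-(benzyloxy)-3-methoxy-5-(4,4,5,5-tetramethyl-1,3,2-dioxaborolan-2-yl)benzaldehyde | COc1cc(C=O)cc(B2OC(C)(C)C(C)(C)O2)c1OCc1ccccc1
F7 | step 8 | 2-(benzyloxy)-1-bromo-5-ethynyl-3-methoxybenzene | COc1cc(C#C)cc(Br)c1OCc1ccccc1
F8 | step 10 | (R)-1-[6,6′-bis(benzyloxy)-3′-ethynyl-5,5′-dimethoxybiphenyl-3-yl]prop-2-en-1-yl acetate | CC(=O)O[C@H](C=C)c3cc(OC)c(OCc9ccccc9)c(-c4cc(C#C)cc(OC)c4OCc9ccccc9)c3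
F9 | step 15 | bis(primary p-toluenesulfonate) of F1 | COc1cc(C#CCO[C@H](c3cc(OC)c(OCc9ccccc9)c(-c4cc(C#CCO[C@H](c6ccc(OCc9ccccc9)c(OC)c6)C(O)COS(=O)(=O)c9ccc(C)cc9)cc(OC)c4OCc9ccccc9)c3)C(O)COS(=O)(=O)c9ccc(C)cc9)ccc1OCc9ccccc9
F10 | step 18 | bis(C7′,C8′-diol) from 23 (both hydroxyls on the face anti to C8–CH2OTBDPS) | COc1cc([C@H](O)[C@@]2(O)CO[C@H](c3cc(OC)c(OCc9ccccc9)c(-c4cc([C@H](O)[C@@]5(O)CO[C@H](c6ccc(OCc9ccccc9)c(OC)c6)[C@H]5CO[Si](c9ccccc9)(c9ccccc9)C(C)(C)C)cc(OC)c4OCc9ccccc9)c3)[C@H]2CO[Si](c9ccccc9)(c9ccccc9)C(C)(C)C)ccc1OCc9ccccc9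
F11 | step 18 | bis(cyclic thionocarbonate) of F10 | COc1cc([C@@H]7OC(=S)O[C@@]72CO[C@H](c3cc(OC)c(OCc9ccccc9)c(-c4cc([C@@H]8OC(=S)O[C@@]85CO[C@H](c6ccc(OCc9ccccc9)c(OC)c6)[C@H]5CO[Si](c9ccccc9)(c9ccccc9)C(C)(C)C)cc(OC)c4OCc9ccccc9)c3)[C@H]2CO[Si](c9ccccc9)(c9ccccc9)C(C)(C)C)ccc1OCc9ccccc9
A1 | alternative 1 | (S)-3-(benzyloxy)-5-[4-(benzyloxy)-3-methoxyphenyl]furan-2(5H)-one | O=C1O[C@H](c2ccc(OCc3ccccc3)c(OC)c2)C=C1OCc1ccccc1
A2 | alternative 1 | ethynyl biaryl carrying protected unit A | COc1cc(C[C@@]2(O)CO[C@H](c3cc(OC)c(OCc9ccccc9)c(-c4cc(C#C)cc(OC)c4OCc9ccccc9)c3)[C@H]2COCc9ccccc9)ccc1OCc9ccccc9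
A3 | alternative 1 | cyclobutene-fused lactone joined to unit A | COc1cc(C[C@@]2(O)CO[C@H](c3cc(OC)c(OCc9ccccc9)c(-c4cc(C7=C[C@@H]8[C@@H](c6ccc(OCc9ccccc9)c(OC)c6)OC(=O)[C@]78OCc9ccccc9)cc(OC)c4OCc9ccccc9)c3)[C@H]2COCc9ccccc9)ccc1OCc9ccccc9
A4 | alternative 2 | bis(α-benzyl-β-benzyloxymethyl-γ-aryl-γ-butyrolactone), α-carbons unspecified | COc1cc(CC2C(=O)O[C@H](c3cc(OC)c(OCc9ccccc9)c(-c4cc(CC5C(=O)O[C@H](c6ccc(OCc9ccccc9)c(OC)c6)[C@H]5COCc9ccccc9)cc(OC)c4OCc9ccccc9)c3)[C@H]2COCc9ccccc9)ccc1OCc9ccccc9
A5 | alternative 2 | bis(α-hydroxy-α-benzyl lactone) | COc1cc(C[C@@]2(O)C(=O)O[C@H](c3cc(OC)c(OCc9ccccc9)c(-c4cc(C[C@@]5(O)C(=O)O[C@H](c6ccc(OCc9ccccc9)c(OC)c6)[C@H]5COCc9ccccc9)cc(OC)c4OCc9ccccc9)c3)[C@H]2COCc9ccccc9)ccc1OCc9ccccc9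
A6 | alternative 3 | biaryl aldehyde carrying protected unit B | O=Cc3cc(OC)c(OCc9ccccc9)c(-c4cc(C[C@@]5(O)CO[C@H](c6ccc(OCc9ccccc9)c(OC)c6)[C@H]5COCc9ccccc9)cc(OC)c4OCc9ccccc9)c3
A7 | alternative 3 | 1,2-diol allylsilane: 2-[4-(benzyloxy)-3-methoxybenzyl]-5-(trimethylsilyl)pent-3-ene-1,2-diol, E alkene, C8′ as in the target | COc1cc(C[C@@](/C=C/C[Si](C)(C)C)(O)CO)ccc1OCc1ccccc1
A8 | alternative 3 | 8-vinyl tetrahydrofuran A joined to unit B | COc1cc(C[C@@]2(O)CO[C@H](c3cc(OC)c(OCc9ccccc9)c(-c4cc(C[C@@]5(O)CO[C@H](c6ccc(OCc9ccccc9)c(OC)c6)[C@H]5COCc9ccccc9)cc(OC)c4OCc9ccccc9)c3)[C@H]2C=C)ccc1OCc9ccccc9
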